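**Assumption:** (S)-(+)-terpinen-4-ol is bought in high ee. Daucane numbering is used: C1 quaternary ring-fusion carbon (Me-15), C4 carbinol carbon bearing iPr, C5 ring-fusion CH, C6 ester carbon, C8 bears the exocyclic C14H2, C9 CHOH, C10 CH2. Target = 6α-(4-hydroxybenzoyloxy)-5αH-dauc-8(14)-ene-4β,9α-diol (Me-15 β).

## Retrosynthetic overview

1. Ferugin ⇒ phenol deacetylation, C9 allylic hydroxylation, C6 acylation and 4-OH-directed C6 reduction of hydroazulenone 8.
2. 8 ⇒ C1–C10 bond by a photochemical 7-endo radical conjugate cyclisation of iodo-enone 7; this closes the seven-membered ring and sets C1 and C5.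
3. 7 ⇒ enal 3 + isoprenol dianion (C6–C7 bond), then iodination and oxidation.
4. 3 ⇒ (S)-terpinen-4-ol by ozonolysis and intramolecular aldol condensation (6 → 5 ring contraction; C4 is bought).
5. Ring order: cyclopentane first (from the chiral pool), seven-membered ring second.

## Route

**Step 1**
Reactants: 1, (S)-(+)-terpinen-4-ol
Product: 2, (3S)-3-hydroxy-6-oxo-3-(propan-2-yl)heptanal (used crude)
Conditions: O3, CH2Cl2/MeOH, −78 °C; then Me2S, −78 → 23 °C
Reagents that add atoms: ozone, [O-][O+]=O
Why: Ozonolysis with reductive work-up cleaves the only alkene to the keto-aldehyde and leaves the bought carbinol stereocentre (future C4) untouched.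

**Step 2**
Reactants: 2
Product: 3, (5R)-5-hydroxy-2-methyl-5-(propan-2-yl)cyclopent-1-ene-1-carbaldehyde
Conditions: Bn2NH·TFA (0.3 equiv), PhH, 23 → 50 °C
Reagents that add atoms: none
Why: Amine-salt intramolecular aldol condensation in which the aldehyde enamine attacks the methyl ketone to form the five-membered ring and the newly formed tertiary C–O (not the iPr-bearing carbinol) is eliminated; no new stereocentre.

**Step 3**
Reactants: 3; 4, 3-methylbut-3-en-1-ol (isoprenol)
Product: 5, 1-[(5R)-5-hydroxy-2-methyl-5-(propan-2-yl)cyclopent-1-en-1-yl]-3-methylidenepentane-1,5-diol (C1 epimer mixture)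
Conditions: 4 (3 equiv), n-BuLi (6 equiv), TMEDA, Et2O–hexane, 0 → 23 °C; then 3, −78 → 0 °C
Reagents that add atoms: none
Why: 1,2-Addition of the allylic lithium of the isoprenol dianion to the enal forms C6–C7 and brings in C7–C10 and C14; the carbinol configuration is irrelevant because it is oxidised in step 5.

**Step 4**
Reactants: 5
Product: 6, 1-[(5R)-5-hydroxy-2-methyl-5-(propan-2-yl)cyclopent-1-en-1-yl]-5-iodo-3-methylidenepentan-1-ol
Conditions: I2 (1.1 equiv), PPh3, imidazole, CH2Cl2, 0 °C
Reagents that add atoms: iodine, II
Why: Appel iodination is selective for the primary alcohol over the hindered secondary allylic and tertiary alcohols.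

**Step 5**
Reactants: 6
Product: 7, 1-[(5R)-5-hydroxy-2-methyl-5-(propan-2-yl)cyclopent-1-en-1-yl]-5-iodo-3-methylidenepentan-1-one
Conditions: Dess–Martin periodinane, NaHCO3, CH2Cl2, 0 → 23 °C
Reagents that add atoms: none
Why: Dess–Martin oxidation of the hindered secondary alcohol under buffered neutral conditions gives the enone without moving the β,γ-alkene into conjugation.

**Step 6 (key step)**
Reactants: 7
Product: 8, 4β-hydroxy-5αH-dauc-8(14)-en-6-one (trans-fused; Me-15 β, 4-OH β, iPr α)
Conditions: 4CzIPN (2 mol %), i-Pr2NEt (3 equiv), LiBF4 (2 equiv), H2O (10 equiv), MeCN (0.01 M), 456 nm LEDs, 23 °C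
Reagents that add atoms: none
Why: Proposed new method: a Li+-templated halogen-atom-transfer photoredox 7-endo-trig Giese cyclisation, in which the photogenerated α-aminoalkyl radical abstracts iodine, the primary C10 radical adds to the Li+-activated enone β-carbon C1, and reduction/protonation by water gives the ketone; the O4–H/Li···O6 chelate tilts the carbonyl oxygen of the s-trans enone to the β face so the C7 chain delivers C10 to the α face of C1 (Me-15 β), and the chelate plus Me-15 shield the β face so C5 is protonated from α (trans fusion, C6 anti to iPr); closest known reaction types are intermolecular halogen-atom-transfer photoredox Giese hydroalkylation and Lewis-acid-accelerated radical conjugate addition, not shown for 7-endo closure onto a fully substituted enone carbon.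

**Step 7**
Reactants: 8
Product: 9, 5αH-dauc-8(14)-ene-4β,6α-diol
Conditions: Me4NBH(OAc)3, MeCN/AcOH, −20 °C
Reagents that add atoms: none
Why: Evans–Saksena hydroxyl-directed reduction, in which the 4β-alkoxyborohydride delivers hydride intramolecularly to the β face of the C6 ketone and so sets 6α-OH.

**Step 8**
Reactants: 9; 10, 4-acetoxybenzoyl chloride
Product: 11, 6α-(4-acetoxybenzoyloxy)-5αH-dauc-8(14)-en-4β-ol
Conditions: pyridine, DMAP (cat.), CH2Cl2, 0 → 23 °C
Reagents that add atoms: none
Why: DMAP-catalysed acylation occurs only at the secondary C6–OH because the tertiary C4–OH is unreactive.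

**Step 9**
Reactants: 11
Product: 12, 6α-(4-acetoxybenzoyloxy)-5αH-dauc-8(14)-ene-4β,9α-diol
Conditions: SeO2 (0.5 equiv), t-BuOOH, CH2Cl2, 0 → 23 °C
Reagents that add atoms: selenium dioxide, O=[Se]=O; tert-butyl hydroperoxide, CC(C)(C)OO
Why: SeO2 allylic hydroxylation (ene reaction then [2,3]-shift, which returns the exocyclic alkene) is expected to take C9–H rather than the hindered, ester-deactivated C7–H and to deliver oxygen to the α face away from Me-15, giving 9α-OH.

**Step 10**
Reactants: 12
Product: 13, ferugin
Conditions: K2CO3 (0.2 equiv), MeOH, 0 °C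
Reagents that add atoms: none
Why: Mild methanolysis cleaves the phenolic acetate selectively, and the resulting phenoxide deactivates the hindered 4-hydroxybenzoate toward further methanolysis.

## Compound list

1 | (S)-(+)-terpinen-4-ol | CC1=CC[C@](O)(C(C)C)CC1 | starting material
2 | (3S)-3-hydroxy-6-oxo-3-(propan-2-yl)heptanal | O=CC[C@](O)(C(C)C)CCC(C)=O | intermediate
3 | (5R)-5-hydroxy-2-methyl-5-(propan-2-yl)cyclopent-1-ene-1-carbaldehyde | O=CC1=C(C)CC[C@@]1(O)C(C)C | intermediate
4 | 3-methylbut-3-en-1-ol (isoprenol) | CC(=C)CCO | starting material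
5 | 1-[(5R)-5-hydroxy-2-methyl-5-isopropylcyclopent-1-en-1-yl]-3-methylidenepentane-1,5-diol (C1 epimers) | OCCC(=C)CC(O)C1=C(C)CC[C@@]1(O)C(C)C | intermediate
6 | 1-[(5R)-5-hydroxy-2-methyl-5-isopropylcyclopent-1-en-1-yl]-5-iodo-3-methylidenepentan-1-ol (C1 epimers) | ICCC(=C)CC(O)C1=C(C)CC[C@@]1(O)C(C)C | intermediate
7 | 1-[(5R)-5-hydroxy-2-methyl-5-isopropylcyclopent-1-en-1-yl]-5-iodo-3-methylidenepentan-1-one | ICCC(=C)CC(=O)C1=C(C)CC[C@@]1(O)C(C)C | intermediate
8 | 4β-hydroxy-5αH-dauc-8(14)-en-6-one | C=C1CC(=O)[C@@H]2[C@](C)(CC[C@@]2(O)C(C)C)CC1 | intermediate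
9 | 5αH-dauc-8(14)-ene-4β,6α-diol | C=C1C[C@H](O)[C@@H]2[C@](C)(CC[C@@]2(O)C(C)C)CC1 | intermediate
10 | 4-acetoxybenzoyl chloride | CC(=O)Oc1ccc(cc1)C(Cl)=O | starting material
11 | 6α-(4-acetoxybenzoyloxy)-5αH-dauc-8(14)-en-4β-ol | C=C1C[C@H](OC(=O)c2ccc(OC(C)=O)cc2)[C@@H]2[C@](C)(CC[C@@]2(O)C(C)C)CC1 | intermediate
12 | 6α-(4-acetoxybenzoyloxy)-5αH-dauc-8(14)-ene-4β,9α-diol | C=C1C[C@H](OC(=O)c2ccc(OC(C)=O)cc2)[C@@H]2[C@](C)(CC[C@@]2(O)C(C)C)C[C@@H]1O | intermediate
13 | ferugin | C=C1C[C@H](OC(=O)c2ccc(O)cc2)[C@@H]2[C@](C)(CC[C@@]2(O)C(C)C)C[C@@H]1O | target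

## Totals and main risks

Total steps: 10. Longest linear sequence: 10 (fully linear; 4 and 10 are bought).

Steps most likely to fail:

1. **Step 6 (proposed new reaction).** Closure onto a fully substituted β-carbon may be slower than premature reduction of the C10 radical or than 5-exo attack on the C6 carbonyl (acyl shift to an allyl radical). The C1 face and the C5 epimer rest on the chelate model, and base equilibration of C5 is not available because it would move the β,γ-alkene into conjugation and risk retro-aldol at C4.
   Fallback (known chemistry): make C1–C10 by a de Mayo-type sequence. Build the 1,4-diketone side chain on 3, convert the methyl ketone to its silyl enol ether, and run the intramolecular enone–alkene [2+2] photocycloaddition (rule-of-five "straight" adduct, C5–C9 and C1–C10 bonds). Fluoride-triggered retro-aldol then opens the cyclobutanol to the 6,9-dione, and C8 methylenation plus C9 reduction replace step 9.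

2. **Step 9.** C7 oxidation, over-oxidation to the enone, or a 9β-alcohol could compete.
   Fallback: isomerise the 8(14)-alkene to the Δ8 isomer, epoxidise from the α face, and open the trisubstituted epoxide to the exo-methylene 9α-alcohol with Cp2TiCl or Et2Al(TMP).

3. **Step 2.** The β-hydroxy aldehyde 2 can retro-aldolise, or the iPr-bearing hydroxyl can be eliminated instead of the new one, giving the wrong cyclopentene.
   Fallback: protect 1 as its TES ether before ozonolysis so that this oxygen can neither leave nor fragment, and remove the TES group before step 6 (two extra steps).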